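**Retrosynthetic overview**

- The target is cut at the aryl–vinyl bond C5–Cα (Heck reaction of an aryl bromide with acrylic acid), then at the coumarate ester C–O bond (Mitsunobu), then back from the primary alcohol to a methyl ester (hydride reduction).
- The strategy rests on the pair of adjacent stereocentres C2 (ring carbon on O1) and C1' (side-chain CH(CH3)). They are joined by bond C2–C1' and flanked by bonds O1–C2 and C1'–C2', so they are the two carbons of an (E)-alkene to which the phenol oxygen and a carbonyl carbon add from opposite faces.
- Key disconnection: the bromo methyl ester goes back to 4-bromo-2-[(E)-but-2-en-1-yl]phenol, CO and methanol; both bonds form in one palladium-triggered oxycarbonylation.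
- The crotylphenol comes from an aryl 1-methylallyl ether (aromatic Claisen), and that from 4-bromophenol and but-3-en-2-ol (Mitsunobu).
- Ring order: both benzene rings are bought; the dihydrofuran ring (O1–C2–C3–C3a–C7a) is the only ring formed, in step 3.

Key step: step 3

Assumption: the sense of induction of the bisoxazoline in step 3 cannot be predicted with confidence; (S,S)-Ph-box is written, and its commercially available enantiomer would be used if a first run shows that it leads to the mirror image of 8.

**Route**

Step 1
Reactants: 1 4-bromophenol; 2 but-3-en-2-ol (racemic)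
Product: 3 1-bromo-4-(but-3-en-2-yloxy)benzene (racemic)
Conditions: PPh3, DIAD, THF, 0 °C to rt
Reagents that add atoms: none
Why: Mitsunobu etherification, in which the phenol is acidic enough to protonate the PPh3–DIAD betaine and its anion displaces the activated secondary allylic alcohol by SN2 to give the branched 1-methylallyl ether; the alcohol is used as the racemate because its stereocentre disappears in step 2.

Step 2
Reactants: 3 1-bromo-4-(but-3-en-2-yloxy)benzene
Product: 5 4-bromo-2-[(E)-but-2-en-1-yl]phenol, via ortho-dienone 4 (not isolated)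
Conditions: N,N-diethylaniline, 190 °C, argon
Reagents that add atoms: none
Why: Aromatic Claisen rearrangement through a chair transition state with the methyl group pseudo-equatorial should give dienone 4, which tautomerises to the phenol carrying the (E)-alkene; the para bromide blocks the para pathway, the two ortho positions are equivalent, and any minor (Z)-isomer would be removed on AgNO3-impregnated silica.

Step 3
Reactants: 5 4-bromo-2-[(E)-but-2-en-1-yl]phenol
Product: 8 methyl (2R)-2-[(2S)-5-bromo-2,3-dihydro-1-benzofuran-2-yl]propanoate, via alkylpalladium chloride 6 (not isolated), via acylpalladium chloride 7 (not isolated)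
Conditions: PdCl2(MeCN)2 (10 mol %), (S,S)-Ph-box [2,2'-(propane-2,2-diyl)bis((4S)-4-phenyl-4,5-dihydro-1,3-oxazole)] (12 mol %, premixed with the palladium salt), p-benzoquinone (2 equiv), LiCl (0.5 equiv), CO (3 bar), MeOH/CH2Cl2 1:1, 0 °C to rt
Reagents that add atoms: carbon monoxide, [C-]#[O+]; methanol, CO
Why: Proposed new method: the cationic (Ph-box)PdCl(alkene) complex of divalent palladium and 5 should be attacked by the phenol oxygen on the alkene face opposite the metal (anti-oxypalladation, because chloride on palladium keeps the phenoxide out of the coordination sphere) to give secondary alkylpalladium 6, which takes up CO with retention at carbon to give acylpalladium 7; methanolysis then releases ester 8 and zerovalent palladium, which p-benzoquinone and the HCl formed return to the divalent state. The closest known reaction types are the palladium-catalysed intramolecular alkoxycarbonylation of hydroxy-alkenes (PdCl2, CuCl2, CO, MeOH; stereospecifically anti on 1,2-disubstituted alkenes) and the enantioselective Wacker-type cyclisation of ortho-allylphenols with chiral bisoxazolines; new is their combination on an (E)-1,2-disubstituted alkene, and p-benzoquinone replaces CuCl2 because stoichiometric CuCl2 would bind the bisoxazoline and supply enough chloride for a ligand-free racemic pathway. The dihydrofuran ring closes in the 5-exo-trig mode (bond O1–C2), preferred over 6-endo closure to a chromane. C2 is set by the ligand, which selects the alkene face that palladium binds and so the face left open to oxygen; C1' is fixed relative to C2 by the (E)-geometry, the anti addition and the retentive CO insertion, which together place O1 and the methyl group syn along C3–C2–C1'–C2' as in the target. The selectivities needed are the syn relative configuration (secured by the (E)-crotyl geometry from step 2), 5-exo regioselectivity (secured by the single CH2 link between arene and alkene), and CO insertion ahead of beta-hydride elimination from 6 and of oxidative addition at C–Br (secured by CO pressure and by the absence of phosphine at room temperature).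

Step 4
Reactants: 8 methyl (2R)-2-[(2S)-5-bromo-2,3-dihydro-1-benzofuran-2-yl]propanoate
Product: 9 (2S)-2-[(2S)-5-bromo-2,3-dihydro-1-benzofuran-2-yl]propan-1-ol
Conditions: LiBH4, THF, 0 °C to rt; aq. NH4Cl
Reagents that add atoms: none
Why: Hydride reduction of the ester by LiBH4 should give the primary alcohol without touching the aryl bromide, and the weakly basic reagent at low temperature should avoid epimerisation at C1' or ring opening by beta-elimination of the phenoxide (the descriptor at C1' changes from R to S only because CH2OH ranks below C2).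

Step 5
Reactants: 9 (2S)-2-[(2S)-5-bromo-2,3-dihydro-1-benzofuran-2-yl]propan-1-ol; 10 p-coumaric acid [(2E)-3-(4-hydroxyphenyl)prop-2-enoic acid]
Product: 11 (2S)-2-[(2S)-5-bromo-2,3-dihydro-1-benzofuran-2-yl]propyl (2E)-3-(4-hydroxyphenyl)prop-2-enoate
Conditions: PPh3, DIAD, THF, 0 °C to rt
Reagents that add atoms: none
Why: Mitsunobu esterification, in which the carboxylic acid of 10 (far more acidic than its phenol) should be the nucleophile that displaces the activated primary alcohol, so the phenol needs no protection and the reaction at CH2 leaves both stereocentres untouched.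

Step 6
Reactants: 11 (2S)-2-[(2S)-5-bromo-2,3-dihydro-1-benzofuran-2-yl]propyl (2E)-3-(4-hydroxyphenyl)prop-2-enoate; 12 acrylic acid
Product: 13 (2E)-3-[(2S)-2-[(2S)-1-{[(2E)-3-(4-hydroxyphenyl)prop-2-enoyl]oxy}propan-2-yl]-2,3-dihydro-1-benzofuran-5-yl]prop-2-enoic acid (CNP0224846.1)
Conditions: Pd(OAc)2 (5 mol %), P(o-tol)3 (12 mol %), Et3N, acrylic acid (3 equiv), DMF, 100 °C; then 1 M HCl
Reagents that add atoms: none
Why: Mizoroki–Heck reaction, in which oxidative addition of zerovalent palladium into the aryl bromide, insertion of acrylic acid (in excess and far more reactive than the disubstituted coumarate alkene) and beta-hydride elimination should give the (E)-cinnamic acid directly.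

**Compound list**

1 | 4-bromophenol | Oc1ccc(Br)cc1 | starting material
2 | but-3-en-2-ol (racemic) | C=CC(C)O | starting material
3 | 1-bromo-4-(but-3-en-2-yloxy)benzene (racemic) | C=CC(C)Oc1ccc(Br)cc1 | intermediate
4 | ortho-dienone: 4-bromo-6-[(E)-but-2-en-1-yl]cyclohexa-2,4-dien-1-one (racemic) | C/C=C/CC1C=C(Br)C=CC1=O | intermediate (not isolated)
5 | 4-bromo-2-[(E)-but-2-en-1-yl]phenol | C/C=C/Cc1cc(Br)ccc1O | intermediate
6 | alkylpalladium chloride: (1R)-1-[(2S)-5-bromo-2,3-dihydro-1-benzofuran-2-yl]ethylpalladium chloride (Ph-box on palladium not drawn) | C[C@@H]([Pd]Cl)[C@@H]1Cc2cc(Br)ccc2O1 | intermediate (not isolated)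
7 | acylpalladium chloride: (2R)-2-[(2S)-5-bromo-2,3-dihydro-1-benzofuran-2-yl]propanoylpalladium chloride (Ph-box on palladium not drawn) | C[C@@H](C(=O)[Pd]Cl)[C@@H]1Cc2cc(Br)ccc2O1 | intermediate (not isolated)
8 | methyl (2R)-2-[(2S)-5-bromo-2,3-dihydro-1-benzofuran-2-yl]propanoate | C[C@@H](C(=O)OC)[C@@H]1Cc2cc(Br)ccc2O1 | intermediate
9 | (2S)-2-[(2S)-5-bromo-2,3-dihydro-1-benzofuran-2-yl]propan-1-ol | C[C@@H](CO)[C@@H]1Cc2cc(Br)ccc2O1 | intermediate
10 | p-coumaric acid, (2E)-3-(4-hydroxyphenyl)prop-2-enoic acid | OC(=O)/C=C/c1ccc(O)cc1 | starting material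
11 | (2S)-2-[(2S)-5-bromo-2,3-dihydro-1-benzofuran-2-yl]propyl (2E)-3-(4-hydroxyphenyl)prop-2-enoate | C[C@@H](COC(=O)/C=C/c1ccc(O)cc1)[C@@H]1Cc2cc(Br)ccc2O1 | intermediate
12 | acrylic acid | C=CC(=O)O | starting material
13 | (2E)-3-[(2S)-2-[(2S)-1-{[(2E)-3-(4-hydroxyphenyl)prop-2-enoyl]oxy}propan-2-yl]-2,3-dihydro-1-benzofuran-5-yl]prop-2-enoic acid | C[C@@H](COC(=O)/C=C/c1ccc(O)cc1)[C@@H]1Cc2cc(/C=C/C(=O)O)ccc2O1 | target

**Step count and risks**

Total step count: 6. Longest linear sequence: 6 steps (from 4-bromophenol 1 to 13).

Steps most likely to fail: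

1. Step 3 (proposed new method). The ligand-bound palladium may discriminate poorly between the alkene faces, part of the material may pass through syn-oxypalladation and end as the C1' epimer, or the chloride-bearing chelate may turn over slowly so that beta-hydride elimination competes. The fallback uses known chemistry, sets out from 5 and returns at 9. The ligand-free conditions PdCl2 (10 mol %), CuCl2 (3 equiv), CO (1 atm), MeOH, rt (stereospecific anti addition) should give, with the correct relative configuration, the racemic methyl 2-(5-bromo-2,3-dihydro-1-benzofuran-2-yl)propanoate F1. LiBH4 in THF should reduce it to the racemic 2-(5-bromo-2,3-dihydro-1-benzofuran-2-yl)propan-1-ol F2. Esterification with (R)-2-methoxy-2-phenylacetic acid (DCC, DMAP, CH2Cl2) should give two diastereomers to be separated by preparative chromatography on silica or by crystallisation: (2S)-2-[(2S)-5-bromo-2,3-dihydro-1-benzofuran-2-yl]propyl (2R)-2-methoxy-2-phenylacetate F3 and (2R)-2-[(2R)-5-bromo-2,3-dihydro-1-benzofuran-2-yl]propyl (2R)-2-methoxy-2-phenylacetate F4. Methanolysis of F3 (K2CO3, MeOH, rt) returns alcohol 9.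

2. Step 6. Oxidative addition into the electron-rich aryl bromide may be slow at a temperature where the coumarate double bond and the free phenol of 11 begin to react (arylation of the coumarate alkene, oligomers), and the ester link may suffer under hot amine base. The fallback sets out from 9 and returns at 13; it moves the Heck reaction ahead of the esterification and masks the acid. A Heck reaction of 9 with tert-butyl acrylate (Pd(OAc)2, P(o-tol)3, Et3N, DMF, 100 °C) should give tert-butyl (2E)-3-{(2S)-2-[(2S)-1-hydroxypropan-2-yl]-2,3-dihydro-1-benzofuran-5-yl}prop-2-enoate F5. Mitsunobu esterification with 10 as in step 5 should give tert-butyl (2E)-3-[(2S)-2-[(2S)-1-{[(2E)-3-(4-hydroxyphenyl)prop-2-enoyl]oxy}propan-2-yl]-2,3-dihydro-1-benzofuran-5-yl]prop-2-enoate F6. CF3CO2H in CH2Cl2 at 0 °C cleaves the tert-butyl ester to 13.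

3. Step 5. The phenol oxygen of 10 may be alkylated in competition with the carboxylate (aryl ether, oligomers), or the betaine may be captured before the acid protonates it. The fallback sets out from 9 and returns at 11; it builds the coumarate double bond on the alcohol instead of esterifying with the preformed acid. Heating 9 with Meldrum's acid in toluene at 100 °C should give the malonic half ester 3-{(2S)-2-[(2S)-5-bromo-2,3-dihydro-1-benzofuran-2-yl]propoxy}-3-oxopropanoic acid F7. Knoevenagel–Doebner condensation of F7 with 4-hydroxybenzaldehyde (pyridine, cat. piperidine, 70 °C) should give 11 with decarboxylation and (E)-geometry.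

**Further compounds**

F1 | step 3 | racemic methyl 2-(5-bromo-2,3-dihydro-1-benzofuran-2-yl)propanoate, (2R,2'S) and (2S,2'R) pair | C[C@@H](C(=O)OC)[C@@H]1Cc2cc(Br)ccc2O1.C[C@H](C(=O)OC)[C@H]1Cc2cc(Br)ccc2O1
F2 | step 3 | racemic 2-(5-bromo-2,3-dihydro-1-benzofuran-2-yl)propan-1-ol, (S,S) and (R,R) pair | C[C@@H](CO)[C@@H]1Cc2cc(Br)ccc2O1.C[C@H](CO)[C@H]1Cc2cc(Br)ccc2O1
F3 | step 3 | (2S)-2-[(2S)-5-bromo-2,3-dihydro-1-benzofuran-2-yl]propyl (2R)-2-methoxy-2-phenylacetate | C[C@@H](COC(=O)[C@H](OC)c1ccccc1)[C@@H]1Cc2cc(Br)ccc2O1
F4 | step 3 | (2R)-2-[(2R)-5-bromo-2,3-dihydro-1-benzofuran-2-yl]propyl (2R)-2-methoxy-2-phenylacetate | C[C@H](COC(=O)[C@H](OC)c1ccccc1)[C@H]1Cc2cc(Br)ccc2O1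
F5 | step 6 | tert-butyl (2E)-3-{(2S)-2-[(2S)-1-hydroxypropan-2-yl]-2,3-dihydro-1-benzofuran-5-yl}prop-2-enoate | C[C@@H](CO)[C@@H]1Cc2cc(/C=C/C(=O)OC(C)(C)C)ccc2O1
F6 | step 6 | tert-butyl (2E)-3-[(2S)-2-[(2S)-1-{[(2E)-3-(4-hydroxyphenyl)prop-2-enoyl]oxy}propan-2-yl]-2,3-dihydro-1-benzofuran-5-yl]prop-2-enoate | C[C@@H](COC(=O)/C=C/c1ccc(O)cc1)[C@@H]1Cc2cc(/C=C/C(=O)OC(C)(C)C)ccc2O1
F7 | step 5 | 3-{(2S)-2-[(2S)-5-bromo-2,3-dihydro-1-benzofuran-2-yl]propoxy}-3-oxopropanoic acid | C[C@@H](COC(=O)CC(=O)O)[C@@H]1Cc2cc(Br)ccc2O1
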